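**Retrosynthetic overview**
- The strategy rests on ring A (C4a, C5, C6, C7, C8, C8a): its oxygens sit meta at C5 and C7 and it shares the C4a–C8a bond with the pyranone ring C. This is the resorcinol monoether pattern that a vinylketene and an alkoxyalkyne deliver.
- The target comes from O-methylation of the chelated 5-hydroxyl of 5-hydroxy-7-methoxy-2-(2,3,4-trimethoxyphenyl)chromen-4-one.
- Ring A is disconnected at C8–C8a (Wolff shift), C5–C6 and C7–C8 ([2+2]) and C4a–C5 (6π closure), giving 2-(diazoacetyl)-6-aryl-4-pyranone and methoxyethyne.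
- The diazo ketone comes from the 6-aryl-4-oxopyran-2-carboxylic acid, made from the aroylacetone and diethyl oxalate; methoxyethyne comes from chloroacetaldehyde dimethyl acetal.
- Ring order: ring B is bought, ring C is closed by acid cyclodehydration, ring A is closed last.

Key step: step 7

Assumption: diazomethane is used as a freshly prepared ethereal solution and treated as a reagent; the tricarbonyl compounds 3 and 5, which are largely enolised, are drawn in their keto forms.

**Route**

Step 1
Reactants: 1 2,3,4-trimethoxyacetophenone; 2 ethyl acetate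
Product: 3 1-(2,3,4-trimethoxyphenyl)butane-1,3-dione
Conditions: NaH (2.5 equiv), EtOAc (4 equiv), THF, 0 °C to reflux; then aq. HCl
Reagents that add atoms: none
Why: Crossed Claisen condensation in which the sodium enolate of the aryl methyl ketone is acetylated by ethyl acetate and the product is held as its stabilised 1,3-diketone enolate until the acid quench.

Step 2
Reactants: 3 1-(2,3,4-trimethoxyphenyl)butane-1,3-dione; 4 diethyl oxalate
Product: 5 ethyl 2,4,6-trioxo-6-(2,3,4-trimethoxyphenyl)hexanoate
Conditions: NaOEt (3 equiv), (CO2Et)2 (1.5 equiv), EtOH, 0 °C to 60 °C; then cold aq. HCl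
Reagents that add atoms: none
Why: Claisen condensation with the non-enolisable oxalate under equilibrating alkoxide conditions, where acylation at the terminal methyl gives a doubly stabilised enolate while any adduct at the central carbon is cleaved back, so the linear trioxo ester should accumulate.

Step 3
Reactants: 5 ethyl 2,4,6-trioxo-6-(2,3,4-trimethoxyphenyl)hexanoate
Product: 7 4-oxo-6-(2,3,4-trimethoxyphenyl)-4H-pyran-2-carboxylic acid, via ethyl ester 6 (not isolated)
Conditions: conc. HCl, AcOH, reflux
Reagents that add atoms: water, O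
Why: Acid-catalysed cyclodehydration of the 1,3,5-tricarbonyl unit (enol oxygen at C6 onto the C2 ketone) closes the 4-pyranone and the same aqueous acid hydrolyses the ester, the classical route to pyranone-2-carboxylic acids; aryl methyl ethers are inert to HCl.

Step 4
Reactants: 7 4-oxo-6-(2,3,4-trimethoxyphenyl)-4H-pyran-2-carboxylic acid
Product: 8 4-oxo-6-(2,3,4-trimethoxyphenyl)-4H-pyran-2-carbonyl chloride
Conditions: (COCl)2 (1.5 equiv), DMF (cat.), CH2Cl2, 0 °C to rt
Reagents that add atoms: oxalyl chloride, O=C(Cl)C(Cl)=O
Why: Acid chloride formation through the Vilsmeier-type chloroiminium catalyst under mild conditions that leave the pyranone and the methyl ethers untouched.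

Step 5
Reactants: 8 4-oxo-6-(2,3,4-trimethoxyphenyl)-4H-pyran-2-carbonyl chloride
Product: 9 2-(2-diazoacetyl)-6-(2,3,4-trimethoxyphenyl)-4H-pyran-4-one
Conditions: CH2N2 (3 equiv), Et2O/CH2Cl2, 0 °C
Reagents that add atoms: diazomethane, C=[N+]=[N-]
Why: C-acylation of diazomethane by the acid chloride (first stage of the Arndt–Eistert sequence), with the excess reagent consuming HCl as chloromethane so that the diazo ketone is not converted into the chloromethyl ketone.

Step 6
Reactants: 10 chloroacetaldehyde dimethyl acetal
Product: 12 methoxyethyne, via sodium methoxyethynide 11 (not isolated)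
Conditions: NaNH2 (3.1 equiv), liq. NH3, −33 °C; NH3 evaporated; sat. aq. NaCl, −70 °C to rt; distilled into a −78 °C trap
Reagents that add atoms: none
Why: Twofold amide-induced elimination (methanol, then HCl) with the third equivalent of base holding the product as its acetylide until the cold aqueous quench, the standard preparation of 1-alkoxyalkynes from chloroacetals.

Step 7
Reactants: 9 2-(2-diazoacetyl)-6-(2,3,4-trimethoxyphenyl)-4H-pyran-4-one; 12 methoxyethyne
Product: 17 5-hydroxy-7-methoxy-2-(2,3,4-trimethoxyphenyl)-4H-chromen-4-one, via pyranonylketene 13 (not isolated), via 3-methoxycyclobutenone 14 (not isolated), via dienylketene 15 (not isolated), via 4a-H dienone 16 (not isolated)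
Conditions: 12 (3 equiv), hν (300 nm, Pyrex), degassed ClCH2CH2Cl (0.05 M), 0–5 °C, sealed vessel; then 80 °C
Reagents that add atoms: none
Why: Proposed new method: irradiation of 9 triggers a Wolff rearrangement in which pyranone C2 shifts to the diazo carbon with loss of N2 (C8–C8a) to give ketene 13, whose carbonyl carbon is attacked by the unsubstituted carbon of 12 so that [2+2] closure gives cyclobutenone 14 (C5–C6 and C7–C8). 14 opens by 4π electrocyclic cleavage of the bond between its carbonyl carbon and the pyranonyl-bearing carbon to dienylketene 15, and ring A is closed by a thermal disrotatory 6π electrocyclisation of the ketene carbon onto pyranone C3 (C4a–C5), after which the 1,3-diketone 16 enolises to the chelated phenol 17. The closest known reaction type is the diazo ketone (Wolff) form of the Danheiser benzannulation, established for aryl, heteroaryl and alkenyl diazomethyl ketones with alkoxy- and siloxyalkynes; what is new is a 4-pyranone C2=C3 bond as the π bond that carries the ketene. No stereocenter survives, since the sp3 carbons of 14 and 16 become sp2 on the way to 17. The regiochemistry the step needs is secured by the polarity of the ynol ether, which places the alkyne oxygen on the carbon bonded to the former diazo carbon (7-OMe) and leaves the ketene oxygen as the 5-OH, and the 6π closure has no choice of site because the other neighbour of C2 is the ring oxygen. Chemoselective excitation is sought by irradiating near 300 nm through Pyrex and not at 254 nm to spare the 4-pyranone chromophore, with excess 12 to outrun ketene dimerisation and a final warming to drive 14 on to 17.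

Step 8
Reactants: 17 5-hydroxy-7-methoxy-2-(2,3,4-trimethoxyphenyl)-4H-chromen-4-one
Product: 18 2',3',4',5,7-pentamethoxyflavone
Conditions: Me2SO4 (3 equiv), K2CO3 (5 equiv), acetone, reflux
Reagents that add atoms: dimethyl sulfate, COS(=O)(=O)OC
Why: Williamson O-methylation in which the hydrogen-bonded 5-hydroxyl, though sluggish, is alkylated by excess dimethyl sulfate and carbonate in refluxing acetone, as is standard for 5-hydroxyflavones.

**Compound list**
1 | 2,3,4-trimethoxyacetophenone | CC(=O)c1ccc(OC)c(OC)c1OC | starting material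
2 | ethyl acetate | CCOC(C)=O | starting material
3 | 1-(2,3,4-trimethoxyphenyl)butane-1,3-dione | CC(=O)CC(=O)c1ccc(OC)c(OC)c1OC | intermediate
4 | diethyl oxalate | CCOC(=O)C(=O)OCC | starting material
5 | ethyl 2,4,6-trioxo-6-(2,3,4-trimethoxyphenyl)hexanoate | CCOC(=O)C(=O)CC(=O)CC(=O)c1ccc(OC)c(OC)c1OC | intermediate
6 | ethyl 4-oxo-6-(2,3,4-trimethoxyphenyl)-4H-pyran-2-carboxylate (not isolated) | CCOC(=O)c1cc(=O)cc(-c2ccc(OC)c(OC)c2OC)o1 | intermediate
7 | 4-oxo-6-(2,3,4-trimethoxyphenyl)-4H-pyran-2-carboxylic acid | OC(=O)c1cc(=O)cc(-c2ccc(OC)c(OC)c2OC)o1 | intermediate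
8 | 4-oxo-6-(2,3,4-trimethoxyphenyl)-4H-pyran-2-carbonyl chloride | ClC(=O)c1cc(=O)cc(-c2ccc(OC)c(OC)c2OC)o1 | intermediate
9 | 2-(2-diazoacetyl)-6-(2,3,4-trimethoxyphenyl)-4H-pyran-4-one | COc1ccc(-c2cc(=O)cc(C(=O)C=[N+]=[N-])o2)c(OC)c1OC | intermediate
10 | chloroacetaldehyde dimethyl acetal | COC(CCl)OC | starting material
11 | sodium methoxyethynide (not isolated) | COC#[C-].[Na+] | intermediate
12 | methoxyethyne | COC#C | intermediate
13 | 2-(2-oxoethenyl)-6-(2,3,4-trimethoxyphenyl)-4H-pyran-4-one, the pyranonylketene (not isolated) | COc1ccc(-c2cc(=O)cc(C=C=O)o2)c(OC)c1OC | intermediate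
14 | 3-methoxy-4-[4-oxo-6-(2,3,4-trimethoxyphenyl)-4H-pyran-2-yl]cyclobut-2-en-1-one, racemic (not isolated) | COC1=CC(=O)C1c1cc(=O)cc(-c2ccc(OC)c(OC)c2OC)o1 | intermediate
15 | 2-(2-methoxy-4-oxobuta-1,3-dien-1-yl)-6-(2,3,4-trimethoxyphenyl)-4H-pyran-4-one, the dienylketene with ketene carbon and pyranonyl group cis (not isolated) | O=C=C/C(OC)=C\c1cc(=O)cc(-c2ccc(OC)c(OC)c2OC)o1 | intermediate
16 | 7-methoxy-2-(2,3,4-trimethoxyphenyl)-4aH-chromene-4,5-dione, racemic keto tautomer (not isolated) | COC1=CC(=O)C2C(=O)C=C(c3ccc(OC)c(OC)c3OC)OC2=C1 | intermediate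
17 | 5-hydroxy-7-methoxy-2-(2,3,4-trimethoxyphenyl)-4H-chromen-4-one | COc1cc(O)c2c(=O)cc(-c3ccc(OC)c(OC)c3OC)oc2c1 | intermediate
18 | 2',3',4',5,7-pentamethoxyflavone | COc1cc(OC)c2c(=O)cc(-c3ccc(OC)c(OC)c3OC)oc2c1 | target

**Step count**
Total steps: 8. Longest linear sequence: 7 steps (steps 1–5, 7 and 8); step 6 is a one-step branch.

**Steps most likely to fail**

Step 7. The light may also excite the aryl-pyranone chromophore and cause photoisomerisation of the pyranone. The ketene may dimerise, or the 6π closure onto the electron-poor C3 may be slow. The fallback leaves the benzannulation and uses known flavone chemistry; it sets out from 1 and returns at 18. Claisen condensation of 1 with diethyl carbonate (NaH, toluene, reflux) should give ethyl 3-oxo-3-(2,3,4-trimethoxyphenyl)propanoate F1. Heating it with phloroglucinol without solvent or acid at about 240 °C (thermal β-keto ester/phloroglucinol chromone condensation) should give 5,7-dihydroxy-2-(2,3,4-trimethoxyphenyl)-4H-chromen-4-one F2. Exhaustive O-methylation (Me2SO4, K2CO3, acetone, reflux) then leads to 18.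

Step 5. Diazomethane may add as a 1,3-dipole across the electron-poor C2=C3 bond of the pyranone, and HCl may capture the diazo ketone as the chloromethyl ketone. The fallback installs the diazo group by diazo transfer instead; it sets out from 8 and returns at 9. Acyl cross-coupling of 8 with MeZnCl and catalytic Pd(PPh3)4 (THF, 0 °C) should give 2-acetyl-6-(2,3,4-trimethoxyphenyl)-4H-pyran-4-one F3. Its lithium enolate (LiN(SiMe3)2, THF, −78 °C) is trifluoroacetylated with CF3CO2CH2CF3 to 4,4,4-trifluoro-1-[4-oxo-6-(2,3,4-trimethoxyphenyl)-4H-pyran-2-yl]butane-1,3-dione F4, used crude. Detrifluoroacetylative diazo transfer (MsN3, Et3N, H2O, MeCN, rt) should then give 9.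

Step 6. The product boils near room temperature, so it may be lost by evaporation, hydration or polymerisation during the aqueous quench and distillation. The fallback avoids methoxyethyne altogether; it sets out from 9 and returns at 18. Under the conditions of step 7, 9 is combined with commercial ethoxyethyne (solution in hexanes) to give 7-ethoxy-5-hydroxy-2-(2,3,4-trimethoxyphenyl)-4H-chromen-4-one F5. Excess BBr3 (CH2Cl2, −78 °C to rt) cleaves all five alkyl ethers to 5,7-dihydroxy-2-(2,3,4-trihydroxyphenyl)-4H-chromen-4-one F6. Exhaustive methylation (Me2SO4, K2CO3, acetone, reflux, under argon) should give 18.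

**Further compounds**
F1 | step 7 | ethyl 3-oxo-3-(2,3,4-trimethoxyphenyl)propanoate | CCOC(=O)CC(=O)c1ccc(OC)c(OC)c1OC
F2 | step 7 | 5,7-dihydroxy-2-(2,3,4-trimethoxyphenyl)-4H-chromen-4-one | COc1ccc(-c2cc(=O)c3c(O)cc(O)cc3o2)c(OC)c1OC
F3 | step 5 | 2-acetyl-6-(2,3,4-trimethoxyphenyl)-4H-pyran-4-one | CC(=O)c1cc(=O)cc(-c2ccc(OC)c(OC)c2OC)o1
F4 | step 5 | 4,4,4-trifluoro-1-[4-oxo-6-(2,3,4-trimethoxyphenyl)-4H-pyran-2-yl]butane-1,3-dione | O=C(CC(=O)C(F)(F)F)c1cc(=O)cc(-c2ccc(OC)c(OC)c2OC)o1
F5 | step 6 | 7-ethoxy-5-hydroxy-2-(2,3,4-trimethoxyphenyl)-4H-chromen-4-one | CCOc1cc(O)c2c(=O)cc(-c3ccc(OC)c(OC)c3OC)oc2c1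
F6 | step 6 | 5,7-dihydroxy-2-(2,3,4-trihydroxyphenyl)-4H-chromen-4-one | Oc1cc(O)c2c(=O)cc(-c3ccc(O)c(O)c3O)oc2c1
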